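The route rests on breaking the C3–C1′ bond at the quaternary peroxy carbon of the 1,2-dioxane (ring atoms O1, O2, C3, C4, C4a, O5, C6, C7, C7a; side chain C1′–C10′): C3 is used as an electrophile, a bicyclic peroxycarbenium ion, instead of being built by C–O bond formation. In the last step both anomers of a cis-fused 3-methoxy peroxyketal lactone ionise to one cation, and ε-attack of a complete pentadienylsilane joins the whole side chain, sets C3 under control of the pseudoaxial lactone oxygen O5 on C4a, and creates the C2′=C3′–C4′=C5′ diene by allylic transposition. The precursor, a peroxyketal carrying only the C4a/C7a stereocentres, comes from ozonolysis/oxa-Michael cyclisation of an enantiopure butenolide.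

Key step: step 9

Remark: (R)-2-methylglycidol is taken as a purchasable single enantiomer; 9 is carried as its mixture of C3 anomers and 19 as the racemate, since both of these stereocentres are erased in step 9.

Step 1
Reactants: 1 (R)-2-methylglycidol; 2 isopropenylmagnesium bromide
Product: 3 (2S)-2,4-dimethylpent-4-ene-1,2-diol
Conditions: 2 (3 equiv), CuI (10 mol%), THF, −30 to 0 °C; aq NH4Cl
Reagents that add atoms: none
Why: Copper-catalysed SN2 opening of the epoxide by the alkenyl Grignard reagent occurs at the unhindered CH2 terminus (the free hydroxyl only consumes one equivalent of 2 as its alkoxide) and breaks no bond to the stereocentre, so (R)-1 gives (S)-3 by a change of CIP priorities alone.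

Step 2
Reactants: 3 (2S)-2,4-dimethylpent-4-ene-1,2-diol
Product: 4 (2S)-2-hydroxy-2,4-dimethylpent-4-enal
Conditions: IBX (1.5 equiv), EtOAc, 75 °C; filter, use as a solution (volatile)
Reagents that add atoms: none
Why: IBX oxidation takes the primary alcohol of the 1,2-diol to the aldehyde without glycol cleavage and cannot oxidise the tertiary alcohol, which leaves the quaternary stereocentre untouched.

Step 3
Reactants: 4 (2S)-2-hydroxy-2,4-dimethylpent-4-enal; 5 (triphenylphosphoranylidene)ketene (Bestmann ylide)
Product: 7 (5S)-5-methyl-5-(2-methylprop-2-en-1-yl)furan-2(5H)-one, via phosphorane ester 6 (not isolated)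
Conditions: toluene, 90 °C
Reagents that add atoms: none
Why: In the Bestmann butenolide synthesis the tertiary hydroxyl adds to the ketene ylide to give the ester-stabilised phosphorane 6, whose intramolecular Wittig reaction with the neighbouring aldehyde closes the five-membered ring (necessarily Z) without touching the stereocentre.

Step 4
Reactants: 7 (5S)-5-methyl-5-(2-methylprop-2-en-1-yl)furan-2(5H)-one
Product: 9 (4aS,7aS)-3-methoxy-3,4a-dimethyltetrahydrofuro[3,2-c][1,2]dioxin-6-one, via methoxy hydroperoxide 8 (not isolated)
Conditions: O3, CH2Cl2/MeOH 4:1, −78 °C (Sudan Red end point); N2 purge, concentrate cold; Et2NH (0.2 equiv), CF3CH2OH, 0 °C to rt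
Reagents that add atoms: ozone [O-][O+]=O; methanol CO
Why: Criegee ozonolysis attacks the electron-rich 1,1-disubstituted alkene and not the electron-poor butenolide, the ketone O-oxide formed by the preferred cycloreversion is trapped by methanol as α-methoxy hydroperoxide 8, and amine-catalysed intramolecular oxa-Michael addition (6-exo-trig) of its OOH to the butenolide can only occur from the face of the tether, so C7a is set cis to the C4a oxygen while the C3 anomers are left as an inconsequential mixture.

Step 5
Reactants: 10 styrene; 11 5-bromopent-1-ene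
Product: 12 [(1E)-5-bromopent-1-en-1-yl]benzene
Conditions: 10 (3 equiv), Grubbs II (2 mol%), CH2Cl2, 40 °C
Reagents that add atoms: none
Why: Ruthenium-catalysed olefin cross-metathesis of a terminal alkene with excess styrene is thermodynamically E-selective and tolerates the primary bromide.

Step 6
Reactants: 13 1,3-bis(trimethylsilyl)propyne; 12 [(1E)-5-bromopent-1-en-1-yl]benzene
Product: 15 trimethyl[(7E)-8-phenyl-3-(trimethylsilyl)oct-7-en-1-yn-1-yl]silane, via lithiated propyne 14 (not isolated)
Conditions: n-BuLi (1.05 equiv), THF, −78 °C; then 12, DMPU, −78 °C to rt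
Reagents that add atoms: none
Why: n-BuLi removes the doubly activated propargylic α-silyl proton of 13 and the ambident anion 14 is alkylated by the primary bromide at its sp3 carbon (the site that also reacts in its Peterson chemistry), which gives the propargylic silane as a racemate whose stereocentre is later destroyed.

Step 7
Reactants: 15 trimethyl[(7E)-8-phenyl-3-(trimethylsilyl)oct-7-en-1-yn-1-yl]silane
Product: 16 trimethyl[(7E)-8-phenyloct-7-en-1-yn-3-yl]silane
Conditions: K2CO3 (0.2 equiv), MeOH, 0 °C to rt
Reagents that add atoms: none
Why: Base-catalysed methanolysis cleaves only the C(sp)–Si bond, because only the acetylide is a good enough leaving group, and leaves the propargylic C(sp3)–Si bond in place.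

Step 8
Reactants: 16 trimethyl[(7E)-8-phenyloct-7-en-1-yn-3-yl]silane; 17 2-bromopropene
Product: 19 trimethyl[(3E,9E)-2-methyl-10-phenyldeca-1,3,9-trien-5-yl]silane, via alkenylzirconocene chloride 18 (not isolated)
Conditions: Cp2Zr(H)Cl (1.1 equiv), THF, rt; then 17 (1.5 equiv), Pd(PPh3)4 (5 mol%), rt; Et3N-deactivated silica
Reagents that add atoms: none
Why: Schwartz hydrozirconation adds Zr–H syn across the terminal alkyne with zirconium on the terminal carbon, much faster than it reacts with the internal styrenyl alkene, and palladium-catalysed Negishi-type coupling of alkenylzirconocene 18 with the alkenyl bromide proceeds with retention to give the (E)-diene.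

Step 9
Reactants: 9 (4aS,7aS)-3-methoxy-3,4a-dimethyltetrahydrofuro[3,2-c][1,2]dioxin-6-one; 19 trimethyl[(3E,9E)-2-methyl-10-phenyldeca-1,3,9-trien-5-yl]silane
Product: 21 plakortolide H, via peroxycarbenium triflate 20 (not isolated)
Conditions: 19 (1.5 equiv), TMSOTf (0.3 equiv), 2,6-di-tert-butyl-4-methylpyridine (0.4 equiv), CH2Cl2, −78 to −40 °C
Reagents that add atoms: none
Why: TMSOTf ionises the exocyclic C3–OMe bond of either anomer of 9 (the ether oxygen is more basic than the peroxide oxygens) to the single planar peroxycarbenium ion 20, the unsubstituted terminal CH2 of 19 (ε to silicon) adds to C3, and the resulting pentadienyl cation, stabilised through the diene by the allylic C–Si bond, loses Me3Si+ to give the transposed diene and return the catalyst. The closest known reactions are the Hosomi–Sakurai substitution of 3-alkoxy-1,2-dioxolanes and -dioxanes through cyclic peroxycarbenium ions and the ε-selective pentadienylation of acetals with 2,4-pentadienylsilanes. No ring is closed: the step forms the C3–C1′ bond on the preformed cis-fused bicycle. C3 is controlled by the ring: in the favoured half-chair of 20 the lactone oxygen O5 on C4a is pseudoaxial and the C4a methyl and C7a–CH2 are pseudoequatorial, and chair-like axial attack then occurs syn to O5, whereas the other half-chair would force attack 1,3-syn-diaxial to the C4a methyl, so C1′ should end cis to O5 and to C7 (3R). The step needs ε over γ regioselectivity, secured by the steric demand of the fully substituted cationic carbon and the unhindered 1,1-disubstituted terminus, and E geometry at both new alkenes, secured by the s-trans diene conformer (C2′=C3′) and by the anti-SE′ conformer in which the C5–H bond of 19 eclipses the diene (C4′=C5′). Excess silane, low temperature and the hindered pyridine should keep the less nucleophilic styrene and product diene, protodesilylation and peroxide fragmentation from competing.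

Compound list
1 | (R)-2-methylglycidol, (2R)-(2-methyloxiran-2-yl)methanol | C[C@@]1(CO)CO1 | starting material
2 | isopropenylmagnesium bromide | CC(=C)[Mg]Br | starting material
3 | (2S)-2,4-dimethylpent-4-ene-1,2-diol | C=C(C)C[C@](CO)(C)O | intermediate
4 | (2S)-2-hydroxy-2,4-dimethylpent-4-enal | C=C(C)C[C@](C=O)(C)O | intermediate
5 | (triphenylphosphoranylidene)ketene (Bestmann ylide) | O=C=C=P(c1ccccc1)(c1ccccc1)c1ccccc1 | starting material
6 | (2S)-2,4-dimethyl-1-oxopent-4-en-2-yl (triphenyl-λ5-phosphanylidene)acetate | C=C(C)C[C@](C=O)(C)OC(=O)C=P(c1ccccc1)(c1ccccc1)c1ccccc1 | intermediate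
7 | (5S)-5-methyl-5-(2-methylprop-2-en-1-yl)furan-2(5H)-one | C=C(C)C[C@]1(C)OC(=O)C=C1 | intermediate
8 | (5S)-5-(2-hydroperoxy-2-methoxypropyl)-5-methylfuran-2(5H)-one (both ketal epimers) | COC(C)(OO)C[C@]1(C)OC(=O)C=C1 | intermediate
9 | (4aS,7aS)-3-methoxy-3,4a-dimethyltetrahydrofuro[3,2-c][1,2]dioxin-6-one (cis-fused γ-lactone/1,2-dioxane, both C3 anomers) | COC1(C)C[C@]2(C)OC(=O)C[C@@H]2OO1 | intermediate
10 | styrene | C=Cc1ccccc1 | starting material
11 | 5-bromopent-1-ene | C=CCCCBr | starting material
12 | [(1E)-5-bromopent-1-en-1-yl]benzene | BrCCC/C=C/c1ccccc1 | intermediate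
13 | 1,3-bis(trimethylsilyl)propyne | C[Si](C)(C)C#CC[Si](C)(C)C | starting material
14 | [1,3-bis(trimethylsilyl)prop-2-yn-1-yl]lithium | C[Si](C)(C)C#CC([Li])[Si](C)(C)C | intermediate
15 | trimethyl[(7E)-8-phenyl-3-(trimethylsilyl)oct-7-en-1-yn-1-yl]silane (racemic) | C[Si](C)(C)C#CC([Si](C)(C)C)CCC/C=C/c1ccccc1 | intermediate
16 | trimethyl[(7E)-8-phenyloct-7-en-1-yn-3-yl]silane (racemic) | C#CC([Si](C)(C)C)CCC/C=C/c1ccccc1 | intermediate
17 | 2-bromopropene | CC(Br)=C | starting material
18 | chloridobis(cyclopentadienyl)[(1E,7E)-8-phenyl-3-(trimethylsilyl)octa-1,7-dien-1-yl]zirconium | Cl[Zr](C1C=CC=C1)(C1C=CC=C1)/C=C/C([Si](C)(C)C)CCC/C=C/c1ccccc1 | intermediate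
19 | trimethyl[(3E,9E)-2-methyl-10-phenyldeca-1,3,9-trien-5-yl]silane (racemic) | C=C(C)/C=C/C([Si](C)(C)C)CCC/C=C/c1ccccc1 | intermediate
20 | bicyclic peroxycarbenium triflate from 9 (C3=O2+ in the dioxane ring, cis-fused lactone intact) | CC=1C[C@]2(C)OC(=O)C[C@@H]2O[O+]=1.[O-]S(=O)(=O)C(F)(F)F | intermediate
21 | plakortolide H, (3R,4aS,7aS)-3,4a-dimethyl-3-[(2E,4E,9E)-2-methyl-10-phenyldeca-2,4,9-trien-1-yl]tetrahydrofuro[3,2-c][1,2]dioxin-6-one | C/C(=C\C=C\CCC/C=C/c1ccccc1)C[C@]1(C)C[C@]2(C)OC(=O)C[C@@H]2OO1 | target

Total step count: 9. Longest linear sequence: 5 (steps 1–4 then 9, or steps 5–8 then 9).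

Steps most likely to fail

1. Step 9. At the hindered, fully substituted peroxycarbenium ion, C–C bond formation may be outrun by heterolytic fragmentation of the peroxide or by proton loss from C4 or the C3 methyl. The secondary silane may also react at its γ-carbon or be protodesilylated. Facial selectivity could be lower than predicted if attack anti to O5 through a twist-boat competes, and the geometry of the new alkenes may be eroded. Fallback (sets out from 8, returns at 21): the C–C bond is made at the open-chain stage and the dioxane is closed last by the classical hydroperoxide oxa-Michael addition. 8, isolated after the ozonolysis of step 4 before any amine is added, would be silylated (Et3SiCl, imidazole, DMF, 0 °C) to the silyl peroxyketal (5S)-5-{2-methoxy-2-[(triethylsilyl)peroxy]propyl}-5-methylfuran-2(5H)-one F1. Ionisation of its methoxy group (TMSOTf or SnCl4, CH2Cl2, −78 °C) gives an unhindered open-chain silylperoxycarbenium ion, which 19 should pentadienylate to the silyl peroxide (5S)-5-{(4E,6E,11E)-2,4-dimethyl-12-phenyl-2-[(triethylsilyl)peroxy]dodeca-4,6,11-trien-1-yl}-5-methylfuran-2(5H)-one F2, as both epimers at the peroxy carbon. Bu4NF/AcOH (THF, 0 °C) should remove silicon, and the peroxide anion should close the ring by 6-exo oxa-Michael addition to the butenolide (cis fusion). This should give 21 together with its C3 epimer (3S,4aS,7aS)-3-epi-plakortolide H F3, to be separated by chromatography. Stereocontrol at C3 is given up in exchange for an unhindered C–C bond formation.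

2. Step 4. The primary ozonide may partition toward formaldehyde O-oxide, leaving the methyl ketone instead of the α-methoxy hydroperoxide. The butenolide alkene may be over-ozonised. Under amine catalysis, β-elimination of the lactone carboxylate or aza-Michael addition may compete with peroxide conjugate addition. Fallback (sets out from 7, returns at 9): ozonolysis in CH2Cl2 with Me2S work-up should give the methyl ketone (5S)-5-methyl-5-(2-oxopropyl)furan-2(5H)-one F4. Acid-catalysed perhydrolysis and ketalisation (urea–H2O2, Sc(OTf)3 cat., MeOH, rt) should convert F4 into 8 without exposing the β-acyloxy ketone to base. 8 would then be cyclised to 9 with Et2NH in CF3CH2OH as in step 4.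

3. Step 3. Addition of the hindered tertiary hydroxyl to the cumulated ylide may be slow at the temperature needed, allowing hemiacetal oligomerisation or α-ketol rearrangement of the α-hydroxy aldehyde, and evaporative loss of this volatile compound. Fallback (sets out from 4, returns at 7): Z-selective Horner–Wadsworth–Emmons olefination under Still–Gennari conditions (methyl bis(2,2,2-trifluoroethyl)phosphonoacetate, KHMDS, 18-crown-6, THF, −78 °C) should give methyl (2Z,4S)-4-hydroxy-4,6-dimethylhepta-2,6-dienoate F5. Its cis-disposed tertiary hydroxyl and ester should lactonise on work-up, or with cat. PPTS in CH2Cl2, to 7.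

Further compounds
F1 | step 9 | (5S)-5-{2-methoxy-2-[(triethylsilyl)peroxy]propyl}-5-methylfuran-2(5H)-one | CC[Si](CC)(CC)OOC(C)(OC)C[C@]1(C)OC(=O)C=C1
F2 | step 9 | (5S)-5-{(4E,6E,11E)-2,4-dimethyl-12-phenyl-2-[(triethylsilyl)peroxy]dodeca-4,6,11-trien-1-yl}-5-methylfuran-2(5H)-one | CC[Si](CC)(CC)OOC(C)(C/C(C)=C/C=C/CCC/C=C/c1ccccc1)C[C@]1(C)OC(=O)C=C1
F3 | step 9 | (3S,4aS,7aS)-3-epi-plakortolide H | C/C(=C\C=C\CCC/C=C/c1ccccc1)C[C@@]1(C)C[C@]2(C)OC(=O)C[C@@H]2OO1
F4 | step 4 | (5S)-5-methyl-5-(2-oxopropyl)furan-2(5H)-one | CC(=O)C[C@]1(C)OC(=O)C=C1
F5 | step 3 | methyl (2Z,4S)-4-hydroxy-4,6-dimethylhepta-2,6-dienoate | C=C(C)C[C@](/C=C\C(=O)OC)(C)O
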